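The target is read as a vinylogous ester: in the tetrahydrobenzofuranone core the enol-ether bond O1–C7a is β to the C6 ketone, and the quaternary carbon C3a is its γ-position. Both rings are therefore formed in one base-catalysed cascade from an acyclic hydroxy ynone. The C2 alkoxide adds 5-exo-dig to the ynone β-carbon C7a and closes the dihydrofuran ring. The resulting vinylogous ester has an acidic C3a–H, and the derived trienolate closes the cyclohexenone ring (C3a–C4) by 6π-electrocyclization anti to the C3 aryl group. C3a is thus set stereoconvergently and C5 by equilibration. The precursor is a linear alkynyl α-methoxyvinyl ketone carrying only the C2/C3 stereocentres.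

Key step: step 5

Assumption: (S)-5-methylfuran-2(5H)-one and methyl 2-methoxyacrylate are taken as purchasable; atom labels follow the benzofuranone numbering of the target (O1, C2, C3, C3a, C4 to C7, C7a).

Step 1
Reactants: 1 (S)-5-methylfuran-2(5H)-one; 2 (3,4,5-trimethoxyphenyl)magnesium bromide; 3 allyl bromide
Product: 5 (3R,4S,5S)-3-allyl-5-methyl-4-(3,4,5-trimethoxyphenyl)dihydrofuran-2(3H)-one, via bromomagnesium enolate 4 (not isolated)
Conditions: 2 (1.5 equiv), CuBr·SMe2 (10 mol %), THF, −78 → −40 °C; then 3 (3 equiv), DMPU, −40 → 0 °C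
Reagents that add atoms: (3,4,5-trimethoxyphenyl)magnesium bromide, COc1cc([Mg]Br)cc(OC)c1OC; allyl bromide, C=CCBr
Why: Copper-catalysed 1,4-addition of the aryl Grignard reagent to the butenolide should take place anti to the C5 methyl group (this fixes the C2/C3 trans relationship of the target), and the enolate is then allylated anti to the new aryl group in a tandem conjugate addition–enolate alkylation; the allyl-bearing centre is planarized again in step 5.

Step 2
Reactants: 5 (3R,4S,5S)-3-allyl-5-methyl-4-(3,4,5-trimethoxyphenyl)dihydrofuran-2(3H)-one; 6 dimethyl (1-diazo-2-oxopropyl)phosphonate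
Product: 8 (2S,3S,4R)-4-ethynyl-3-(3,4,5-trimethoxyphenyl)hept-6-en-2-ol, via lactol 7 (not isolated)
Conditions: i-Bu2AlH (1.1 equiv), CH2Cl2, −78 °C; then MeOH, K2CO3 (3 equiv), 6 (1.5 equiv), −78 °C → rt
Reagents that add atoms: dimethyl (1-diazo-2-oxopropyl)phosphonate (Ohira–Bestmann reagent), CC(=O)C(=[N+]=[N-])P(=O)(OC)OC
Why: Half-reduction of the lactone to the lactol followed by Seyferth–Gilbert homologation with the Ohira–Bestmann reagent turns the lactone carbonyl carbon into the internal alkyne carbon (future C7a) and frees the C2 hydroxyl; C2 and C3 are untouched, and any epimerization α to the transient aldehyde is harmless because that centre is erased in step 5.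

Step 3
Reactants: 9 methyl 2-methoxyacrylate; 10 N,O-dimethylhydroxylamine hydrochloride
Product: 11 N,2-dimethoxy-N-methylprop-2-enamide
Conditions: i-PrMgCl (2.2 equiv), THF, −20 → 0 °C
Reagents that add atoms: N,O-dimethylhydroxylamine hydrochloride, CNOC.Cl
Why: Weinreb amidation of the ester by the chloromagnesium amide formed in situ should be clean because the α-methoxy group makes the acrylate a poor conjugate acceptor; no stereocentre is formed.

Step 4
Reactants: 8 (2S,3S,4R)-4-ethynyl-3-(3,4,5-trimethoxyphenyl)hept-6-en-2-ol; 11 N,2-dimethoxy-N-methylprop-2-enamide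
Product: 12 (6R,7S,8S)-6-allyl-8-hydroxy-2-methoxy-7-(3,4,5-trimethoxyphenyl)non-1-en-4-yn-3-one
Conditions: n-BuLi (2.05 equiv), THF, −78 °C; then 11 (1.3 equiv), −78 → −30 °C; inverse quench into AcOH/THF at −78 °C
Reagents that add atoms: N,2-dimethoxy-N-methylprop-2-enamide, C=C(OC)C(=O)N(C)OC
Why: In this Weinreb ketone synthesis the acetylide of the alkoxide–acetylide dianion adds once to the amide and the chelated tetrahedral intermediate releases the ynone only on cold acidic quench, which should prevent over-addition, amine conjugate addition and premature cyclization; no stereocentre is formed.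

Step 5
Reactants: 12 (6R,7S,8S)-6-allyl-8-hydroxy-2-methoxy-7-(3,4,5-trimethoxyphenyl)non-1-en-4-yn-3-one
Product: 15 (2S,3R,3aR,5R)-3a-allyl-5-methoxy-2-methyl-3-(3,4,5-trimethoxyphenyl)-3,3a,4,5-tetrahydrobenzofuran-6(2H)-one, via alkylidenetetrahydrofuran 13 (not isolated), via potassium trienolate 14 (not isolated)
Conditions: t-BuOK (0.3 equiv), THF/t-BuOH (5:1), 0.01 M, 0 °C → rt, then 50 °C
Reagents that add atoms: none
Why: Proposed new method: catalytic tert-butoxide forms the C2 alkoxide, which adds 5-exo-dig to the ynone β-carbon C7a (oxa-Michael addition) and closes the dihydrofuran ring as vinylogous ester 13; removal of its γ-hydrogen at C3a gives trienolate 14 (C3a=C7a–C7=C6(O−)–C5(OMe)=C4), which closes the six-membered ring by disrotatory 6π-electrocyclization (equivalently an intramolecular vinylogous Michael addition of C3a to C4), and protonation at C5 returns the catalyst, so the step is an isomerization of 12. The closest known reaction types are the base-mediated 5-exo-dig cyclization of hydroxy ynones to 2-acylmethylene tetrahydrofurans and the 6π-electrocyclization of 2-oxy-substituted hexatrienes to cyclohexadienol derivatives; their union in one cascade that builds a quaternary centre is the untested part. C3a is controlled by the C3 aryl group on the ring just formed: C4 should bond to the planar C3a on the face opposite the aryl group, as electrophiles do with β-aryl butyrolactone enolates, which places the allyl group cis to the aryl group, and because C3a is trigonal in 14 both C3a epimers of 12 converge. C5 is set under thermodynamic control by reversible enolization in tert-butanol, the methoxy group taking the equatorial position trans to the pseudo-axial allyl group. The step needs O-attack at C7a and not at the vinyl ketone terminus C4, and C–C closure at C3a and not at C7; ring size secures both (five- against nine-membered, six- against four-membered), and the linear ynone cannot bring C3a and C4 together until the first ring has closed. The main uncertainty is the rate of the electrocyclization with the allyl group on the inside of the triene terminus.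

Compound list
1 | (S)-5-methylfuran-2(5H)-one | C[C@@H]1OC(=O)C=C1 | starting material
2 | (3,4,5-trimethoxyphenyl)magnesium bromide | COc1cc([Mg]Br)cc(OC)c1OC | starting material
3 | allyl bromide | C=CCBr | starting material
4 | bromomagnesium enolate of (4S,5S)-5-methyl-4-(3,4,5-trimethoxyphenyl)dihydrofuran-2(3H)-one | C[C@@H]1OC(O[Mg]Br)=C[C@H]1c1cc(OC)c(OC)c(OC)c1 | intermediate
5 | (3R,4S,5S)-3-allyl-5-methyl-4-(3,4,5-trimethoxyphenyl)dihydrofuran-2(3H)-one (all-trans) | C=CC[C@H]1C(=O)O[C@@H](C)[C@@H]1c1cc(OC)c(OC)c(OC)c1 | intermediate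
6 | dimethyl (1-diazo-2-oxopropyl)phosphonate | CC(=O)C(=[N+]=[N-])P(=O)(OC)OC | starting material
7 | (3R,4S,5S)-3-allyl-5-methyl-4-(3,4,5-trimethoxyphenyl)tetrahydrofuran-2-ol (lactol, both anomers) | C=CC[C@H]1C(O)O[C@@H](C)[C@@H]1c1cc(OC)c(OC)c(OC)c1 | intermediate
8 | (2S,3S,4R)-4-ethynyl-3-(3,4,5-trimethoxyphenyl)hept-6-en-2-ol | C[C@H](O)[C@@H]([C@@H](CC=C)C#C)c1cc(OC)c(OC)c(OC)c1 | intermediate
9 | methyl 2-methoxyacrylate | C=C(OC)C(=O)OC | starting material
10 | N,O-dimethylhydroxylamine hydrochloride | CNOC.Cl | starting material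
11 | N,2-dimethoxy-N-methylprop-2-enamide | C=C(OC)C(=O)N(C)OC | intermediate
12 | (6R,7S,8S)-6-allyl-8-hydroxy-2-methoxy-7-(3,4,5-trimethoxyphenyl)non-1-en-4-yn-3-one | C[C@H](O)[C@@H]([C@@H](CC=C)C#CC(=O)C(OC)=C)c1cc(OC)c(OC)c(OC)c1 | intermediate
13 | 1-[(3R,4S,5S)-3-allyl-5-methyl-4-(3,4,5-trimethoxyphenyl)dihydrofuran-2(3H)-ylidene]-3-methoxybut-3-en-2-one (E/Z mixture) | C=CC[C@H]1C(=CC(=O)C(OC)=C)O[C@@H](C)[C@@H]1c1cc(OC)c(OC)c(OC)c1 | intermediate
14 | potassium 1-[(4R,5S)-3-allyl-5-methyl-4-(3,4,5-trimethoxyphenyl)-4,5-dihydrofuran-2-yl]-3-methoxybuta-1,3-dien-2-olate | C=CCC1=C(C=C([O-])C(OC)=C)O[C@@H](C)[C@@H]1c1cc(OC)c(OC)c(OC)c1.[K+] | intermediate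
15 | (2S,3R,3aR,5R)-3a-allyl-5-methoxy-2-methyl-3-(3,4,5-trimethoxyphenyl)-3,3a,4,5-tetrahydrobenzofuran-6(2H)-one | C=CC[C@]12C[C@@H](OC)C(=O)C=C1O[C@@H](C)[C@@H]2c1cc(OC)c(OC)c(OC)c1 | target

Total step count: 5. Longest linear sequence: 4 steps (steps 1, 2, 4 and 5); step 3 is a one-step side branch.

Steps most likely to fail

Step 5 (Proposed new method). The cascade may stall after the oxa-Michael addition if the electrocyclization is slow with the allyl group pointing into the triene, bond formation at C3a may occur in part on the aryl face, and the vinyl ketone may oligomerize under base. The fallback uses known chemistry, leaves the route at lactone 5 and returns at 15. 3,3-Dimethoxybutan-2-one loses methanol on heating with catalytic TsOH to give 3-methoxybut-3-en-2-one F1. The lithium enolate of 5 (LiN(i-Pr)2, THF, −78 °C) adds to F1 in a Michael reaction on the face opposite the aryl group and gives (3R,4R,5S)-3-allyl-3-(2-methoxy-3-oxobutyl)-5-methyl-4-(3,4,5-trimethoxyphenyl)dihydrofuran-2(3H)-one F2. t-BuOK in THF then brings about the Dieckmann-type acylation of the methyl ketone enolate by the lactone carbonyl, which opens the lactone to (4R)-4-allyl-4-[(1R,2S)-2-hydroxy-1-(3,4,5-trimethoxyphenyl)propyl]-6-methoxycyclohexane-1,3-dione F3. TsOH in toluene with removal of water closes the O1–C7a bond by intramolecular vinylogous esterification and equilibrates C5, giving 15.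

Step 4. The dianion may add in conjugate fashion to the acrylamide or start its polymerization, and the hydroxy ynone may cyclize or decompose during quench and isolation. The fallback reverses the polarity of the fragment union, leaves the route at 8 and returns at 12. Silylation of 8 (TESCl, imidazole, DMF) gives triethyl{[(2S,3S,4R)-4-ethynyl-3-(3,4,5-trimethoxyphenyl)hept-6-en-2-yl]oxy}silane F4. Lithiation (n-BuLi, THF, −78 °C) and acylation with N-methoxy-N-methylcarbamoyl chloride give (4R,5S,6S)-4-allyl-N-methoxy-N-methyl-6-(triethylsilyloxy)-5-(3,4,5-trimethoxyphenyl)hept-2-ynamide F5. 1-Methoxyvinyllithium (methyl vinyl ether, t-BuLi, THF, −78 → 0 °C) adds once to give (6R,7S,8S)-6-allyl-2-methoxy-8-(triethylsilyloxy)-7-(3,4,5-trimethoxyphenyl)non-1-en-4-yn-3-one F6, and buffered HF·pyridine in THF removes the silyl group to give 12.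

Step 1. The Grignard reagent may add 1,2 to the lactone carbonyl, and the magnesium enolate may be allylated incompletely or twice. The fallback separates the two bond formations, leaves the route at 1 and returns at 5. Rhodium-catalysed conjugate addition of (3,4,5-trimethoxyphenyl)boronic acid ([RhCl(cod)]2, aqueous KOH, dioxane, 50 °C) anti to the methyl group gives (4S,5S)-5-methyl-4-(3,4,5-trimethoxyphenyl)dihydrofuran-2(3H)-one F7. Its lithium enolate (LiN(i-Pr)2, THF, −78 °C) is then allylated with allyl bromide anti to the aryl group to give 5.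

Further compounds
F1 | step 5 | 3-methoxybut-3-en-2-one | CC(=O)C(OC)=C
F2 | step 5 | (3R,4R,5S)-3-allyl-3-(2-methoxy-3-oxobutyl)-5-methyl-4-(3,4,5-trimethoxyphenyl)dihydrofuran-2(3H)-one (mixture at the methoxy-bearing carbon) | C=CC[C@]1(CC(OC)C(C)=O)C(=O)O[C@@H](C)[C@@H]1c1cc(OC)c(OC)c(OC)c1
F3 | step 5 | (4R)-4-allyl-4-[(1R,2S)-2-hydroxy-1-(3,4,5-trimethoxyphenyl)propyl]-6-methoxycyclohexane-1,3-dione (mixture at C6) | C=CC[C@@]1(CC(OC)C(=O)CC1=O)[C@H]([C@H](C)O)c1cc(OC)c(OC)c(OC)c1
F4 | step 4 | triethyl{[(2S,3S,4R)-4-ethynyl-3-(3,4,5-trimethoxyphenyl)hept-6-en-2-yl]oxy}silane | C[C@H](O[Si](CC)(CC)CC)[C@@H]([C@@H](CC=C)C#C)c1cc(OC)c(OC)c(OC)c1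
F5 | step 4 | (4R,5S,6S)-4-allyl-N-methoxy-N-methyl-6-(triethylsilyloxy)-5-(3,4,5-trimethoxyphenyl)hept-2-ynamide | C[C@H](O[Si](CC)(CC)CC)[C@@H]([C@@H](CC=C)C#CC(=O)N(C)OC)c1cc(OC)c(OC)c(OC)c1
F6 | step 4 | (6R,7S,8S)-6-allyl-2-methoxy-8-(triethylsilyloxy)-7-(3,4,5-trimethoxyphenyl)non-1-en-4-yn-3-one | C[C@H](O[Si](CC)(CC)CC)[C@@H]([C@@H](CC=C)C#CC(=O)C(OC)=C)c1cc(OC)c(OC)c(OC)c1
F7 | step 1 | (4S,5S)-5-methyl-4-(3,4,5-trimethoxyphenyl)dihydrofuran-2(3H)-one | C[C@@H]1OC(=O)C[C@H]1c1cc(OC)c(OC)c(OC)c1
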